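Ring B is disconnected at C2'–C3' and C4'–C5'. The C2'–N1'–C5' unit becomes the glycine imine of a ring A aldehyde, and C3'/C4' come from an alkene that serves as an acetylene equivalent. One silver-catalysed azomethine ylide [3+2] cycloaddition of methyl N-[(1-Boc-pyrrol-2-yl)methylidene]glycinate with (E)-1,2-bis(phenylsulfonyl)ethene forms both C–C bonds and closes ring B as a pyrrolidine already attached to ring A. The step exploits the fact that N1' of ring B is flanked by C2' (bearing ring A) and C5' (bearing bromine): the ester left at C5' is later exchanged for that bromine by bromodecarboxylation, and the two sulfonyl groups depart on aromatization. Bromination of the remaining positions completes the target.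

Key step: step 2

Remark on the dipolarophile: it carries two sulfonyl groups because a single sulfonyl group (at C3') would leave no acidic hydrogen β to the leaving group, so aromatization would need an added oxidant; the second sulfonyl group at C4' sits β to the ester, so DBU alone should deliver the pyrrole.
Remark on stereochemistry: adduct 6 is racemic and is drawn as expected for an endo approach; this is a working assumption without consequence, since step 3 removes all four stereocentres and the target has none.
Remark on materials: 1, 2 and 5 are taken as purchased.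

Step 1
Reactants: 1 tert-butyl 2-formylpyrrole-1-carboxylate; 2 glycine methyl ester hydrochloride
Product: 4 methyl (E)-N-[(1-tert-butoxycarbonylpyrrol-2-yl)methylidene]glycinate, via glycine methyl ester 3 (not isolated)
Conditions: Et3N (1.1 equiv), MgSO4, CH2Cl2, rt; filter, concentrate, use crude
Reagents that add atoms: none
Why: Imine condensation of an aldehyde with a primary amine: triethylamine frees amine 3 from its hydrochloride, MgSO4 binds the water formed, the less hindered (E)-aldimine should result, and the N-Boc carbamate should not be attacked under these mild conditions.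

Step 2
Reactants: 4 methyl (E)-N-[(1-tert-butoxycarbonylpyrrol-2-yl)methylidene]glycinate; 5 (E)-1,2-bis(phenylsulfonyl)ethene
Product: 6 methyl 5-(1-tert-butoxycarbonylpyrrol-2-yl)-3,4-bis(phenylsulfonyl)pyrrolidine-2-carboxylate (racemic)
Conditions: AgOAc (10 mol %), Et3N (20 mol %), THF, rt, dark, Ar
Reagents that add atoms: none
Why: AgOAc binds the imine nitrogen and the ester carbonyl of 4, and triethylamine then removes the acidified glycine α-hydrogen to give an N-metallated, W-shaped azomethine ylide that adds across the electron-poor alkene 5; the closest known reaction type is the silver acetate/amine-catalysed 1,3-dipolar cycloaddition of aryl aldimines of glycine esters with sulfonyl alkenes. Ring B closes in a suprafacial [3+2] mode, formally a Michael addition of the glycine carbon (forming C4'–C5') followed by a 5-endo-trig Mannich closure of the α-sulfonyl carbanion onto the silver-bound imine carbon (forming C2'–C3'). The cis relation of C2' and C5' follows from the W geometry of the chelated dipole, the trans relation of C3' and C4' is carried over from the (E)-alkene, and the sulfonyl group at C3' is expected cis to ring A through an endo approach beneath the metal; the adduct is racemic. Because none of the four stereocentres survives step 3, only chemoselectivity is needed: cycloaddition must outrun hydrolysis of the imine and conjugate addition of the amine base or of the adduct N–H to 5. This is secured by the N-Boc group, which removes the acidic ring A N–H (no silver pyrrolide) and keeps the aldimine electrophilic, and by the C2-symmetric dipolarophile, which leaves no regiochemical choice.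

Step 3
Reactants: 6 methyl 5-(1-tert-butoxycarbonylpyrrol-2-yl)-3,4-bis(phenylsulfonyl)pyrrolidine-2-carboxylate
Product: 8 methyl 5-(1-tert-butoxycarbonylpyrrol-2-yl)-1H-pyrrole-2-carboxylate, via sulfonyl dihydropyrrole ester 7 (not isolated)
Conditions: DBU (4 equiv), CH2Cl2, 0 °C → rt
Reagents that add atoms: none
Why: Two successive E1cB eliminations of benzenesulfinate: DBU removes the C5' hydrogen α to the ester and expels the β-sulfinate at C4' to give enamino ester 7, N–H deprotonation of 7 then drives vinylogous loss of the C3' sulfinate, and the 2H-pyrrole formed should tautomerize to the aromatic 1H-pyrrole without any oxidant and without loss of the N-Boc group.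

Step 4
Reactants: 8 methyl 5-(1-tert-butoxycarbonylpyrrol-2-yl)-1H-pyrrole-2-carboxylate
Product: 11 1H,1'H-2,2'-bipyrrole-5-carboxylic acid, via N-H methyl ester 9 (not isolated), via sodium carboxylate 10 (not isolated)
Conditions: NaOH (5 equiv), MeOH/H2O, 60 °C, Ar; then 1 M HCl, 0 °C, to pH 3–4
Reagents that add atoms: sodium hydroxide, [Na+].[OH-]
Why: Hydroxide should first cleave the acyl-activated N-Boc carbamate of ring A (acyl substitution releasing the pyrrolide, tert-butanol and carbonate) and then saponify the methyl ester, while cold, mild acidification should free the acid without the acid-promoted decarboxylation to which pyrrole-2-carboxylic acids are prone.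

Step 5
Reactants: 11 1H,1'H-2,2'-bipyrrole-5-carboxylic acid
Product: 13 3,3',4,4',5,5'-hexabromo-1H,1'H-2,2'-bipyrrole, via pentabromo acid 12 (not isolated)
Conditions: NBS (6.3 equiv), THF/DMF, −40 °C → rt, dark, Ar; aq. Na2S2O3 work-up
Reagents that add atoms: N-bromosuccinimide, O=C1CCC(=O)N1Br
Why: Electrophilic aromatic substitution by NBS should brominate the five free positions of the electron-rich bipyrrole, and ipso attack at C5' with loss of CO2 (bromodecarboxylation of a pyrrole-2-carboxylic acid) should install the sixth bromine; the order of the six substitutions is immaterial because all partly brominated acids converge on 13, with 12 taken as the last of them.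

Compound list
1 | tert-butyl 2-formylpyrrole-1-carboxylate | O=Cc1cccn1C(=O)OC(C)(C)C | starting material
2 | glycine methyl ester hydrochloride | COC(=O)CN.Cl | starting material
3 | glycine methyl ester (free base) | COC(=O)CN | intermediate (not isolated)
4 | methyl (E)-N-[(1-tert-butoxycarbonylpyrrol-2-yl)methylidene]glycinate | COC(=O)C/N=C/c1cccn1C(=O)OC(C)(C)C | intermediate
5 | (E)-1,2-bis(phenylsulfonyl)ethene | O=S(=O)(/C=C/S(=O)(=O)c1ccccc1)c1ccccc1 | starting material
6 | methyl 5-(1-tert-butoxycarbonylpyrrol-2-yl)-3,4-bis(phenylsulfonyl)pyrrolidine-2-carboxylate; racemic, one enantiomer drawn; C2 ester and C5 pyrrolyl cis, C4 sulfonyl cis to the pyrrolyl, C3 sulfonyl trans to the C2 ester and to the C4 sulfonyl (pyrrolidine C5, C4, C3, C2 = C2', C3', C4', C5') | COC(=O)[C@@H]1[C@@H](S(=O)(=O)c2ccccc2)[C@H](S(=O)(=O)c2ccccc2)[C@@H](N1)c1cccn1C(=O)OC(C)(C)C | intermediate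
7 | methyl 5-(1-tert-butoxycarbonylpyrrol-2-yl)-4-(phenylsulfonyl)-4,5-dihydro-1H-pyrrole-2-carboxylate; racemic, 4,5-cis drawn | COC(=O)C1=C[C@H](S(=O)(=O)c2ccccc2)[C@@H](N1)c1cccn1C(=O)OC(C)(C)C | intermediate (not isolated)
8 | methyl 5-(1-tert-butoxycarbonylpyrrol-2-yl)-1H-pyrrole-2-carboxylate | COC(=O)c1ccc([nH]1)-c1cccn1C(=O)OC(C)(C)C | intermediate
9 | methyl 1H,1'H-2,2'-bipyrrole-5-carboxylate | COC(=O)c1ccc([nH]1)-c1ccc[nH]1 | intermediate (not isolated)
10 | sodium 1H,1'H-2,2'-bipyrrole-5-carboxylate | [Na+].[O-]C(=O)c1ccc([nH]1)-c1ccc[nH]1 | intermediate (not isolated)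
11 | 1H,1'H-2,2'-bipyrrole-5-carboxylic acid | OC(=O)c1ccc([nH]1)-c1ccc[nH]1 | intermediate
12 | 3,3',4,4',5-pentabromo-1H,1'H-2,2'-bipyrrole-5'-carboxylic acid (assumed last intermediate before loss of CO2) | OC(=O)c1[nH]c(-c2[nH]c(Br)c(Br)c2Br)c(Br)c1Br | intermediate (not isolated)
13 | 3,3',4,4',5,5'-hexabromo-1H,1'H-2,2'-bipyrrole | Brc1[nH]c(-c2[nH]c(Br)c(Br)c2Br)c(Br)c1Br | target

Total step count: 5. Longest linear sequence: 5 steps (1 → 4 → 6 → 8 → 11 → 13).

Steps most likely to fail

Step 2. The cycloaddition may be eroded by hydrolysis of the glycine aldimine, by open-chain conjugate addition without ring closure, or by addition of the adduct N–H to a second molecule of 5. The fallback closes ring B by C–N bond formation from a vinyl azide instead of by cycloaddition. It sets out from aldehyde 1 and returns at 8. A Wittig reaction of 1 with (triphenylphosphoranylidene)acetaldehyde (toluene, 80 °C) should give tert-butyl 2-[(E)-3-oxoprop-1-en-1-yl]pyrrole-1-carboxylate F1. Condensation of F1 with methyl azidoacetate (NaOMe, MeOH, −20 °C) should give methyl (2Z,4E)-2-azido-5-(1-tert-butoxycarbonylpyrrol-2-yl)penta-2,4-dienoate F2. Treatment of F2 with catalytic ZnI2 (CH2Cl2, rt) or brief heating in toluene should expel dinitrogen and form the N1'–C2' bond, giving pyrrole ester 8.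

Step 5. Ipso substitution at C5' may stop short, leaving the carboxyl group in place, or excess NBS may degrade the electron-rich bipyrrole oxidatively before all six positions are filled. The fallback separates decarboxylation from halogenation; it sets out from acid 11 and returns at target 13. Heating 11 in ethanolamine (170 °C, Ar) should give 1H,1'H-2,2'-bipyrrole F3 by thermal decarboxylation. Sixfold C–H bromination of F3 with NBS (6 equiv, THF, −78 °C → rt, dark) should then give 13.

Step 3. The sequence may stall after the first elimination, or the base may open the β-amino sulfone by a retro-Mannich pathway. The fallback replaces the double elimination by reduction followed by oxidation; it sets out from adduct 6 and returns at 8. Reductive elimination of the vicinal disulfone with sodium amalgam (Na2HPO4, MeOH/THF, −20 °C; Julia-type) should give methyl cis-5-(1-tert-butoxycarbonylpyrrol-2-yl)-2,5-dihydro-1H-pyrrole-2-carboxylate F4. Dehydrogenation of F4 with MnO2 (CH2Cl2, rt) should then give 8.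

Further compounds
F1 | step 2 | tert-butyl 2-[(E)-3-oxoprop-1-en-1-yl]pyrrole-1-carboxylate | O=C/C=C/c1cccn1C(=O)OC(C)(C)C
F2 | step 2 | methyl (2Z,4E)-2-azido-5-(1-tert-butoxycarbonylpyrrol-2-yl)penta-2,4-dienoate | COC(=O)/C(N=[N+]=[N-])=C/C=C/c1cccn1C(=O)OC(C)(C)C
F3 | step 5 | 1H,1'H-2,2'-bipyrrole | c1cc(-c2ccc[nH]2)[nH]c1
F4 | step 3 | methyl cis-5-(1-tert-butoxycarbonylpyrrol-2-yl)-2,5-dihydro-1H-pyrrole-2-carboxylate (racemic) | COC(=O)[C@@H]1C=C[C@@H](N1)c1cccn1C(=O)OC(C)(C)C
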